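**Retrosynthetic overview**
1. The target is the reduced (hydroquinone) form of a chromone-5,8-quinone. Cutting the C6–CH2 bond of the prenyl group gives 7-methoxy-3-aryl-chromene-4,5,8-trione, whose only unsubstituted quinone carbon is C6, and a prenylstannane.
2. The strategy rests on ring A: the oxygens on C5 and C8 are para to each other, with the C7 methoxy and C6 prenyl groups between them. The C5 oxygen is therefore introduced late, by para oxidation of an 8-phenol whose para carbon C5 still carries hydrogen.
3. The 8-hydroxy-7-methoxyisoflavone is cut at O1–C2 and C2–C3 to a 2,3-dihydroxy-4-methoxydeoxybenzoin and a one-carbon unit from DMF.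
4. The deoxybenzoin comes from Friedel–Crafts acylation of 3-methoxycatechol with 2,4,5-trimethoxyphenylacetic acid. Only one of the two catechol hydroxyls has a free ortho carbon, so the acylation itself decides which oxygen becomes O1 and which stays as the 8-OH.
5. Ring order: rings A and B are bought, and ring C is the only ring made (step 2). The target has no stereocentre.

Key step: step 3

Remark on the chemistry: the sp3 carbons that appear in two in-flask intermediates are racemic and are lost again, and the enamine geometry of the ring-closure intermediate is of no consequence.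

**Route**

Step 1
Reactants: 1 3-methoxycatechol; 2 2,4,5-trimethoxyphenylacetic acid
Product: 3 1-(2,3-dihydroxy-4-methoxyphenyl)-2-(2,4,5-trimethoxyphenyl)ethanone
Conditions: BF3·OEt2 (neat), 85 °C; then aq. NaOAc
Reagents that add atoms: none
Why: Friedel–Crafts acylation promoted by BF3 should go to C6 of 1, the only carbon that is ortho to a hydroxyl (so the new ketone is held by BF3 coordination to the neighbouring oxygen) and also para to the methoxy group, since the C2 hydroxyl has no free ortho carbon.

Step 2
Reactants: 3 1-(2,3-dihydroxy-4-methoxyphenyl)-2-(2,4,5-trimethoxyphenyl)ethanone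
Product: 5 8-hydroxy-7-methoxy-3-(2,4,5-trimethoxyphenyl)chromen-4-one, via enaminone 4 (not isolated)
Conditions: BF3·OEt2, DMF, rt; then MsCl, DMF, 60–80 °C; then H2O
Reagents that add atoms: N,N-dimethylformamide (DMF), CN(C)C=O
Why: Vilsmeier-type aminomethylenation of the activated methylene by the iminium salt formed from DMF and MsCl gives enaminone 4, and the ortho phenol then adds to its β-carbon and expels Me2NH (6-endo addition–elimination) to close ring C, leaving the second phenol as the 8-OH.

Step 3
Reactants: 5 8-hydroxy-7-methoxy-3-(2,4,5-trimethoxyphenyl)chromen-4-one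
Product: 7 7-methoxy-3-(2,4,5-trimethoxyphenyl)chromene-4,5,8-trione, via C5 aminoxy adduct 6 (not isolated)
Conditions: ON(SO3K)2 (Fremy's salt, 2.5 equiv), KH2PO4, H2O–acetone, rt
Reagents that add atoms: potassium nitrosodisulfonate ON(SO3K)2, [O]N(S(=O)(=O)[O-])S(=O)(=O)[O-].[K+].[K+]
Why: In this Teuber oxidation one nitroxyl radical abstracts the hydrogen of the unchelated 8-OH, a second one couples through its oxygen with the para carbon C5 of the phenoxyl radical to give dienone 6, and loss of HN(SO3K)2 across the C5–H and O–N bonds leaves the C5 carbonyl. The closest known reaction type is the Fremy's salt oxidation of phenols with a free para position to para-quinones, as used on 8-hydroxyquinolines and related benzo-fused heterocyclic phenols. No ring is closed and no stereocentre remains, because the sp3 carbon of 6 is lost in the elimination. The step needs para rather than ortho attack, and the substrate secures this because C5 is the only unsubstituted carbon that carries spin density, the ortho carbons being C7 with its methoxy group and the ring-fusion carbon C8a. It also needs selectivity for ring A, which should follow because ring B has no free phenol and the pyranone is inert to the nitroxyl radical.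

Step 4
Reactants: 7 7-methoxy-3-(2,4,5-trimethoxyphenyl)chromene-4,5,8-trione; 8 tributyl(3-methylbut-2-enyl)stannane
Product: 11 5,8-dihydroxy-7-methoxy-6-(3-methylbut-2-enyl)-3-(2,4,5-trimethoxyphenyl)chromen-4-one, via quinol stannyl ether 9 (not isolated), via hydroquinone stannyl ether 10 (not isolated)
Conditions: BF3·OEt2, CH2Cl2, –78 to –40 °C; cold 0.5 M HCl quench; aq. Na2S2O4 wash
Reagents that add atoms: none
Why: In this Naruta-type allylation of a quinone, the BF3-activated C8 carbonyl (the only quinone carbonyl that is not a vinylogous ester) should take the γ-carbon of 8 (SE2') to give quinol 9, whose [3,3] shift delivers the prenyl group with its normal connectivity to C6, the sole unsubstituted quinone carbon, and enolisation gives 10, which the acid quench frees as the hydroquinone; the Na2S2O4 wash only returns any product that unreacted quinone has oxidised.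

**Compound list**
1 | 3-methoxycatechol | COc1cccc(O)c1O | starting material
2 | 2,4,5-trimethoxyphenylacetic acid | COc1cc(OC)c(CC(=O)O)cc1OC | starting material
3 | 1-(2,3-dihydroxy-4-methoxyphenyl)-2-(2,4,5-trimethoxyphenyl)ethanone | COc1ccc(C(=O)Cc2cc(OC)c(OC)cc2OC)c(O)c1O | intermediate
4 | 3-(dimethylamino)-1-(2,3-dihydroxy-4-methoxyphenyl)-2-(2,4,5-trimethoxyphenyl)prop-2-en-1-one (enamine geometry not fixed; formed and consumed in the flask) | COc1ccc(C(=O)C(=CN(C)C)c2cc(OC)c(OC)cc2OC)c(O)c1O | intermediate
5 | 8-hydroxy-7-methoxy-3-(2,4,5-trimethoxyphenyl)chromen-4-one | COc1cc(OC)c(-c2coc3c(O)c(OC)ccc3c2=O)cc1OC | intermediate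
6 | dipotassium salt of 5-[bis(sulfonato)aminooxy]-7-methoxy-3-(2,4,5-trimethoxyphenyl)-5H-chromene-4,8-dione (racemic at C5; formed and consumed in the flask) | COc1cc(OC)c(C2=COC3=C(C2=O)C(ON(S(=O)(=O)[O-])S(=O)(=O)[O-])C=C(OC)C3=O)cc1OC.[K+].[K+] | intermediate
7 | 7-methoxy-3-(2,4,5-trimethoxyphenyl)chromene-4,5,8-trione | COc1cc(OC)c(C2=COC3=C(C2=O)C(=O)C=C(OC)C3=O)cc1OC | intermediate
8 | tributyl(3-methylbut-2-enyl)stannane | CCCC[Sn](CCCC)(CCCC)CC=C(C)C | starting material
9 | 7-methoxy-8-(2-methylbut-3-en-2-yl)-8-(tributylstannyloxy)-3-(2,4,5-trimethoxyphenyl)-8H-chromene-4,5-dione (racemic at C8; formed and consumed in the flask) | COc1cc(OC)c(C2=COC3=C(C2=O)C(=O)C=C(OC)C3(O[Sn](CCCC)(CCCC)CCCC)C(C)(C)C=C)cc1OC | intermediate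
10 | 5-hydroxy-7-methoxy-6-(3-methylbut-2-enyl)-8-(tributylstannyloxy)-3-(2,4,5-trimethoxyphenyl)chromen-4-one (formed and consumed in the flask) | COc1cc(OC)c(-c2coc3c(O[Sn](CCCC)(CCCC)CCCC)c(OC)c(CC=C(C)C)c(O)c3c2=O)cc1OC | intermediate
11 | 5,8-dihydroxy-7-methoxy-6-(3-methylbut-2-enyl)-3-(2,4,5-trimethoxyphenyl)chromen-4-one | COc1cc(OC)c(-c2coc3c(O)c(OC)c(CC=C(C)C)c(O)c3c2=O)cc1OC | target

**Step count**
Total steps: 4. Longest linear sequence: 4 steps (1 or 2 to 11).

**Steps most likely to fail**

Step 3. Hydrogen abstraction may be slow on a phenol that is deactivated by the meta acyl carbon C4a. The nitroxyl radical may also couple at the methoxy-bearing ortho carbon C7 and lead to an ortho-quinone by loss of methanol, and water may open the electron-poor pyranone of the product during the oxidation. The fallback sets out from 5 and comes back at 7. Elbs persulfate oxidation (K2S2O8 in cold dilute aqueous KOH–pyridine), in which the phenolate attacks the peroxide oxygen through its para carbon, should give potassium 8-hydroxy-7-methoxy-4-oxo-3-(2,4,5-trimethoxyphenyl)chromen-5-yl sulfate F1. Warming the acidified aqueous phase (HCl, a little Na2SO3) should hydrolyse the sulfate to 5,8-dihydroxy-7-methoxy-3-(2,4,5-trimethoxyphenyl)chromen-4-one F2. Ag2O with Na2SO4 in dry CH2Cl2 then oxidises F2 to quinone 7 without water.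

Step 4. The quinol from the hindered γ-terminus may fail to undergo the [3,3] shift, the slow transfer of the bulky prenyl group may let electron transfer to the quinone compete, and BF3 may cyclise the new prenyl group onto the 5-OH to a dimethylchroman. The fallback sets out from 7 and comes back at 11. It makes the C6–C bond with an unhindered allyl group and builds the trisubstituted alkene afterwards under neutral conditions. Allyltributylstannane with BF3·OEt2 in CH2Cl2 at –78 °C, followed by the same quench, should give 6-allyl-5,8-dihydroxy-7-methoxy-3-(2,4,5-trimethoxyphenyl)chromen-4-one F3. Olefin cross-metathesis of F3 with excess 2-methylbut-2-ene and the second-generation Grubbs catalyst in CH2Cl2 at 40 °C then converts the allyl group into the prenyl group of 11.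

Step 1. Acylation may go to C4 of 1 (ortho to the methoxy group and para to the C1 hydroxyl), a second molecule of 2 may acylate the electron-rich ring of 2, and hot BF3·OEt2 may cleave aryl methyl ethers. The fallback sets out from 2 and comes back at 3. Acylation of pyrogallol (benzene-1,2,3-triol) with 2 in BF3·OEt2, where the symmetry of the triol leaves only one kind of ortho-hydroxy position, should give 1-(2,3,4-trihydroxyphenyl)-2-(2,4,5-trimethoxyphenyl)ethanone F4. MeI (1 equiv) with NaHCO3 in DMF at 40 °C should then methylate only the 4-OH, the most acidic phenol because it is para to the ketone and not hydrogen-bonded to it, and give 3.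

**Further compounds**
F1 | step 3 | potassium 8-hydroxy-7-methoxy-4-oxo-3-(2,4,5-trimethoxyphenyl)chromen-5-yl sulfate | COc1cc(OC)c(-c2coc3c(O)c(OC)cc(OS(=O)(=O)[O-])c3c2=O)cc1OC.[K+]
F2 | step 3 | 5,8-dihydroxy-7-methoxy-3-(2,4,5-trimethoxyphenyl)chromen-4-one | COc1cc(OC)c(-c2coc3c(O)c(OC)cc(O)c3c2=O)cc1OC
F3 | step 4 | 6-allyl-5,8-dihydroxy-7-methoxy-3-(2,4,5-trimethoxyphenyl)chromen-4-one | COc1cc(OC)c(-c2coc3c(O)c(OC)c(CC=C)c(O)c3c2=O)cc1OC
F4 | step 1 | 1-(2,3,4-trihydroxyphenyl)-2-(2,4,5-trimethoxyphenyl)ethanone | COc1cc(OC)c(CC(=O)c2ccc(O)c(O)c2O)cc1OC
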